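Assumption: the hydrogen sulfate groups of 13 and 14 are written as free acids, as in the target formula. In the flask and on isolation they are ammonium or sodium salts, and the free acid is released only by cold cation exchange just before use.

Compounds are numbered 1–14 in the order in which they appear in the steps; the list follows step 8.

## Analysis of the target

Compound 14 is a flavonol: benzene ring A fused to 4-pyranone ring C (together the 4H-chromen-4-one), with a catechol-derived phenyl ring B on C2. It has no stereocentre, so the problem is one of oxygen differentiation. Five ring oxygens are in three states: methyl ether at O7, hydrogen sulfate at O3, O5 and O4', free hydroxyl at O3'. The free O3'–H sits next to the sulfated O4', so the two catechol oxygens must be distinguished before sulfation. O5 is hydrogen-bonded to the C4 carbonyl, which makes it easy to leave alone in an alkylation but slow to sulfate. The sulfate monoesters are salts, cleave in acid and cannot be purified on silica, so they come last, and anything removed after them must leave under neutral or basic conditions; the pyranone is itself opened by hot strong alkali. The strategy rests on ring A: C5, C7 and C8a carry oxygen in a 1,3,5 pattern, the pattern of phloroglucinol 7, whose three ring carbons and three hydroxyls are equivalent. C4 can therefore be joined to any ring carbon (C4a) and O1–C2 closed through either neighbouring hydroxyl with one outcome.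

## Retrosynthetic reasoning

14 from 13. The last bond cut is the O3'–S bond of a methanesulfonate. A sulfonate on O3' is inert to everything that precedes it (enolate, oxidant, heat, carbonate, hydrogenation, sulfation) and leaves under base, the one medium in which sulfate monoester anions are unreactive. The forward step must cleave the sulfonate faster than base attacks C2 of the pyranone.

13 from 12. The three O–S bonds at O3, O5 and O4' are cut together. Putting them on in one late step keeps every earlier intermediate neutral and chromatographable. The forward step needs an electrophilic sulfating agent forceful enough for the chelated O5–H, with O3' blocked.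

12 from 11. Two benzyl C–O bonds are cut, at O3 and O4'. These are exactly the oxygens that must be free for sulfation together with the never-protected O5, so one hydrogenolysis exposes the full sulfation set. The sulfonate, the methyl ether and the C2=C3 bond must survive.

11 from 10. The O7–CH3 bond is cut. Of the two free hydroxyls in 10, O7–H is the more acidic and unhindered and O5–H is chelated, so the difference between O7 and O5 in the target comes from the substrate itself.

10 from 6 and 7. This is the central disconnection: C4–C4a and O1–C2 are cut, which removes ring C and separates ring A from the rest. Cutting here gives the symmetric arene 7 on one side and a three-carbon unit already carrying O3 and ring B on the other, so no regiochemical question arises on ring A and the C3 oxygen needs no later oxidation. The forward reaction must acylate a ring carbon of 7 with the ester carbon of 6, through ketene 8 and triketone 9, then close the ring by dehydration onto the aryl ketone, in the chromone and not the coumarin sense.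

6 from 2 and 3 by way of 5. The ketone is taken back to the secondary alcohol of 5, and the C2–C3 bond (flavone numbering) is cut as an aldol between aldehyde 2 and enolate 4 of ester 3. The cut falls between the two oxygenated carbons, so each fragment is a simple commercial-type building block. Stereochemistry at both carbons is irrelevant because both centres become sp2.

2 from 1. The sulfonate O–S bond is cut; 1 is bought with O4 already benzylated and O3 free, so the catechol differentiation that the target demands is purchased and not made.

## Alternatives that were turned down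

Alternative 1: Ring A from a pyrone.
- Disconnection: C4a–C8a of ring A; the arene is unravelled to a polyketide chain stored as 2-pyrone A1.
- Key step: Mg(OMe)2 in methanol would open the lactone of A1, and the doubly activated methylene (future C4a) would attack the freed ester carbon (future C8a) in a Claisen condensation, aromatising to chalcone A2.
- For it: O7 is a methyl ether from the outset, so O5 and O7 need no selective alkylation. The benzyl on O3' can be removed last by neutral hydrogenolysis, which is gentler than the aqueous base used here in step 8. On both points it is stronger than the chosen route.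
- Against it: A2 still lacks ring C and the C3 oxygen. The oxidative closure of a 2'-hydroxychalcone that carries a second ortho oxygen tends toward five-membered benzofuranone closure instead of the flavonol. The opened chain can also take an aldol course in place of the Claisen course.
- Comparison: the step count is similar (about seven), but two steps carry real risk where the chosen route has one. The chosen route forms ring C, installs O3 and attaches ring A in a single operation.

Alternative 2: Benzoin closure of C3–C4.
- Disconnection: the C3–C4 bond, leading back to dialdehyde A3.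
- Key step: a triazolium-derived carbene would convert the ring A aldehyde of A3 to its Breslow intermediate, which adds to the tethered aliphatic aldehyde (6-exo-trig) to give trans-dihydroflavonol A4.
- For it: catalytic, near room temperature, and every oxygen is already differentiated (O5 and O4' as acetals, O7 methyl, O3' benzyl), again allowing a final hydrogenolysis. In mildness of the ring closure and of the end-game it is stronger than the melt and the base step of the chosen route.
- Against it: A3 needs a ring A salicylaldehyde with three differently treated oxygens, which gives up the symmetry advantage. Its α-aryl-α-aryloxy acetaldehyde is prone to enolisation and oxidation. The aliphatic aldehyde is the better carbene acceptor, so the wrong acyloin regiochemistry is a real possibility.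
- Comparison: A4 has two stereocentres that must be erased by a further dehydrogenation, so stereocontrol is spent for nothing. With acetal removal, sulfation and hydrogenolysis the route is clearly longer than eight steps; the chosen route makes the flavonol oxidation level directly.

Alternative 3: Ring B by cycloaddition.
- Disconnection: C2'–C3' and C1'–C6' of ring B, leading to alkyne A5 and furan A6.
- Key step: Diels–Alder addition of A5 and A6, then ZnI2 opening of the oxygen bridge, would give phenol A7.
- For it: the O3'/O4' distinction follows from the mechanism (the bridge oxygen becomes O3'–H, the furan alkoxy becomes O4'), and the plan is convergent.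
- Against it: it constructs the one ring that can be bought already differentiated. A5 requires a full ring A/ring C synthesis with O3 and the O5/O7 distinction before the key step, and A6 is a sensitive electron-rich furan. Two regiochemical events must both go the right way, and the Lewis acid must spare two acetals and a 4-methoxybenzyl ether.
- Comparison: the free hydroxyl of A7 is the one that must stay free, so it has to be re-protected before acid deprotection, sulfation and final release, four more steps. The chosen route gets the same catechol distinction from commercial aldehyde 1 in one sulfonylation.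

Key step: step 4

## Route

Step 1
Reactants: 1 4-(benzyloxy)-3-hydroxybenzaldehyde
Product: 2 2-(benzyloxy)-5-formylphenyl methanesulfonate
Conditions: MsCl (1.2 equiv), Et3N (1.5 equiv), CH2Cl2, 0 °C
Reagents that add atoms: methanesulfonyl chloride, CS(=O)(=O)Cl
Why: O-sulfonylation of a phenol; the phenol is the only nucleophile present and the aldehyde is untouched, so the mesylate should form cleanly and mark O3' for the rest of the route.

Step 2
Reactants: 2 2-(benzyloxy)-5-formylphenyl methanesulfonate; 3 ethyl benzyloxyacetate
Product: 5 ethyl 2-(benzyloxy)-3-[4-(benzyloxy)-3-(methanesulfonyloxy)phenyl]-3-hydroxypropanoate (racemic syn/anti mixture), via lithium enolate 4 (not isolated)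
Conditions: 3 (1.2 equiv), LiN(SiMe3)2 (1.15 equiv), THF, −78 °C; then 2, −78 °C; AcOH quench at −78 °C
Reagents that add atoms: none
Why: Lithium ester enolate aldol addition; the preformed chelated enolate 4 should add to the non-enolisable aryl aldehyde at −78 °C much faster than it can remove a proton from the mesyl methyl group, and the cold acid quench prevents retro-aldol. The two new stereocentres form without control, which is acceptable because both become sp2 in steps 3 and 4.

Step 3
Reactants: 5 ethyl 2-(benzyloxy)-3-[4-(benzyloxy)-3-(methanesulfonyloxy)phenyl]-3-hydroxypropanoate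
Product: 6 ethyl 2-(benzyloxy)-3-[4-(benzyloxy)-3-(methanesulfonyloxy)phenyl]-3-oxopropanoate (racemic)
Conditions: Dess–Martin periodinane (1.3 equiv), CH2Cl2, 0 °C to rt
Reagents that add atoms: none
Why: Dess–Martin oxidation of a benzylic secondary alcohol under near-neutral conditions, which avoids retro-aldol cleavage and leaves benzyl ethers and the mesylate alone; both diastereomers of 5 converge on the same racemic β-keto ester.

Step 4
Reactants: 6 ethyl 2-(benzyloxy)-3-[4-(benzyloxy)-3-(methanesulfonyloxy)phenyl]-3-oxopropanoate; 7 phloroglucinol
Product: 10 3-(benzyloxy)-2-[4-(benzyloxy)-3-(methanesulfonyloxy)phenyl]-5,7-dihydroxy-4H-chromen-4-one, via aroyl(benzyloxy)ketene 8 (not isolated), via C-acylphloroglucinol diketone 9 (not isolated)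
Conditions: anhydrous 7 (2 equiv), neat melt, Ar, 240 °C, EtOH and H2O distilled out
Reagents that add atoms: none
Why: This is a Mentzer pyrone synthesis, the thermal condensation of a phenol with a β-keto ester. In the melt 6 should lose ethanol from its enol to give acylketene 8 (direct ester exchange is the alternative path), and an electron-rich ring carbon of 7 takes up the ketene carbon, which becomes C4 and forms the C4–C4a bond of triketone 9. A hydroxyl ortho to the new acyl group then adds to the aryl ketone in a 6-exo-trig closure and the hemiketal loses water, forming O1–C2 and ring C as a 4-pyranone. No stereocentre is created, and the labile one of 6 disappears in 8. The chromone sense is expected because, without acid, the ketone is not activated for attack by the ring carbon, while the ketene or ester carbon is the acylating centre; the ester carbon therefore ends on carbon and the ketone carbon on oxygen. Ring A needs no regiocontrol, since every ring carbon of 7 is equivalent and either ortho hydroxyl of 9 gives the same product. Benzyl ethers and the aryl mesylate have no low-energy pathway in a neutral melt, and the excess of 7 should suppress a second annulation on 10.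

Step 5
Reactants: 10 3-(benzyloxy)-2-[4-(benzyloxy)-3-(methanesulfonyloxy)phenyl]-5,7-dihydroxy-4H-chromen-4-one
Product: 11 3-(benzyloxy)-2-[4-(benzyloxy)-3-(methanesulfonyloxy)phenyl]-5-hydroxy-7-methoxy-4H-chromen-4-one
Conditions: MeI (1.1 equiv), K2CO3 (1.2 equiv), acetone, rt to 40 °C
Reagents that add atoms: iodomethane, CI
Why: Williamson O-methylation; the 7-OH is para-conjugated to the C4 carbonyl and the most acidic phenol, while the 5-OH is locked in a hydrogen bond to that carbonyl, so one equivalent of MeI with a weak base should methylate O7 only.

Step 6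
Reactants: 11 3-(benzyloxy)-2-[4-(benzyloxy)-3-(methanesulfonyloxy)phenyl]-5-hydroxy-7-methoxy-4H-chromen-4-one
Product: 12 3,5-dihydroxy-2-[4-hydroxy-3-(methanesulfonyloxy)phenyl]-7-methoxy-4H-chromen-4-one (rhamnetin 3'-O-mesylate)
Conditions: H2 (1 atm), 10% Pd/C, THF/MeOH, rt
Reagents that add atoms: none
Why: Catalytic hydrogenolysis of benzyl ethers; aryl mesylates and aryl methyl ethers are inert to these conditions, and the tetrasubstituted vinylogous-ester C2=C3 bond should not be reduced at ambient pressure.

Step 7
Reactants: 12 3,5-dihydroxy-2-[4-hydroxy-3-(methanesulfonyloxy)phenyl]-7-methoxy-4H-chromen-4-one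
Product: 13 7-methoxy-2-[3-(methanesulfonyloxy)-4-(sulfooxy)phenyl]-4-oxo-4H-chromene-3,5-diyl bis(hydrogen sulfate) (isolated as ammonium salt)
Conditions: SO3·NMe3 (15 equiv), Et3N, MeCN, 100 °C (sealed vessel, microwave heating); size-exclusion chromatography
Reagents that add atoms: sulfur trioxide–trimethylamine complex, C[N+](C)(C)S(=O)(=O)[O-]
Why: O-sulfation of phenolic and enolic hydroxyls with an amine–SO3 complex; O3–H and O4'–H should react readily, the chelated O5–H is the reason for the large excess and the heat, and the mesylate keeps O3' out of the reaction. The basic medium holds the products as stable ammonium sulfates.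

Step 8
Reactants: 13 7-methoxy-2-[3-(methanesulfonyloxy)-4-(sulfooxy)phenyl]-4-oxo-4H-chromene-3,5-diyl bis(hydrogen sulfate)
Product: 14 rhamnetin 3,5,4'-tri-O-sulfate, 2-[3-hydroxy-4-(sulfooxy)phenyl]-7-methoxy-4-oxo-4H-chromene-3,5-diyl bis(hydrogen sulfate) (isolated as sodium salt)
Conditions: NaOH (0.5 M aq.), rt to 40 °C; CO2 to pH 7–8; desalting on Sephadex G-10
Reagents that add atoms: none
Why: Alkaline cleavage of an aryl methanesulfonate, by hydroxide attack at sulfur or by elimination to sulfene, releasing the 3'-phenoxide. Sulfate monoester anions repel hydroxide and are cleaved by acid, not base, and 3-O-substituted flavones are opened only by hot concentrated alkali, so dilute base near room temperature should take the mesylate alone.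

## Compound list

1 | 4-(benzyloxy)-3-hydroxybenzaldehyde | O=Cc1ccc(OCc2ccccc2)c(O)c1 | starting material
2 | 2-(benzyloxy)-5-formylphenyl methanesulfonate | O=Cc1ccc(OCc2ccccc2)c(OS(C)(=O)=O)c1 | intermediate
3 | ethyl benzyloxyacetate | CCOC(=O)COCc1ccccc1 | starting material
4 | lithium 2-(benzyloxy)-1-ethoxyethen-1-olate (chelated geometry expected, enolate oxygen cis to benzyloxy) | [Li+].CCO/C([O-])=C/OCc1ccccc1 | intermediate
5 | ethyl 2-(benzyloxy)-3-[4-(benzyloxy)-3-(methanesulfonyloxy)phenyl]-3-hydroxypropanoate (racemic, syn/anti mixture, configuration not controlled) | CCOC(=O)C(OCc1ccccc1)C(O)c1ccc(OCc2ccccc2)c(OS(C)(=O)=O)c1 | intermediate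
6 | ethyl 2-(benzyloxy)-3-[4-(benzyloxy)-3-(methanesulfonyloxy)phenyl]-3-oxopropanoate (racemic, enolisable centre) | CCOC(=O)C(OCc1ccccc1)C(=O)c1ccc(OCc2ccccc2)c(OS(C)(=O)=O)c1 | intermediate
7 | phloroglucinol (benzene-1,3,5-triol) | Oc1cc(O)cc(O)c1 | starting material
8 | 2-(benzyloxy)-3-[4-(benzyloxy)-3-(methanesulfonyloxy)phenyl]-3-oxoprop-1-en-1-one (acylketene) | O=C=C(OCc1ccccc1)C(=O)c1ccc(OCc2ccccc2)c(OS(C)(=O)=O)c1 | intermediate
9 | 2-(benzyloxy)-1-[4-(benzyloxy)-3-(methanesulfonyloxy)phenyl]-3-(2,4,6-trihydroxyphenyl)propane-1,3-dione (racemic) | O=C(c1c(O)cc(O)cc1O)C(OCc1ccccc1)C(=O)c1ccc(OCc2ccccc2)c(OS(C)(=O)=O)c1 | intermediate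
10 | 3-(benzyloxy)-2-[4-(benzyloxy)-3-(methanesulfonyloxy)phenyl]-5,7-dihydroxy-4H-chromen-4-one | O=c1c(OCc2ccccc2)c(-c2ccc(OCc3ccccc3)c(OS(C)(=O)=O)c2)oc2cc(O)cc(O)c12 | intermediate
11 | 3-(benzyloxy)-2-[4-(benzyloxy)-3-(methanesulfonyloxy)phenyl]-5-hydroxy-7-methoxy-4H-chromen-4-one | COc1cc(O)c2c(=O)c(OCc3ccccc3)c(-c3ccc(OCc4ccccc4)c(OS(C)(=O)=O)c3)oc2c1 | intermediate
12 | 3,5-dihydroxy-2-[4-hydroxy-3-(methanesulfonyloxy)phenyl]-7-methoxy-4H-chromen-4-one | COc1cc(O)c2c(=O)c(O)c(-c3ccc(O)c(OS(C)(=O)=O)c3)oc2c1 | intermediate
13 | 7-methoxy-2-[3-(methanesulfonyloxy)-4-(sulfooxy)phenyl]-4-oxo-4H-chromene-3,5-diyl bis(hydrogen sulfate) | COc1cc(OS(=O)(=O)O)c2c(=O)c(OS(=O)(=O)O)c(-c3ccc(OS(=O)(=O)O)c(OS(C)(=O)=O)c3)oc2c1 | intermediate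
14 | rhamnetin 3,5,4'-tri-O-sulfate | COc1cc(OS(=O)(=O)O)c2c(=O)c(OS(=O)(=O)O)c(-c3ccc(OS(=O)(=O)O)c(O)c3)oc2c1 | target

## Step count and risk

Total steps: 8. Longest linear sequence: 8 steps (1 to 14); 3 and 7 enter as purchased materials.

Step 4 (key step). The most likely failures are thermal transfer of a benzyl group from oxygen to the very electron-rich ring of 7, hydrolytic and decarboxylative breakdown of 6 if the melt is not dry, a second annulation on the product, and closure in the coumarin sense. The fallback builds ring C from the other side, setting out from 7 and 2 and returning at 10.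
- From 7, a Hoesch acylation with benzyloxyacetonitrile (HCl, ZnCl2, Et2O, 0 °C, then hot water) should give 2-(benzyloxy)-1-(2,4,6-trihydroxyphenyl)ethan-1-one F1.
- From 2, Pinnick oxidation (NaClO2, NaH2PO4, 2-methylbut-2-ene) should give 4-(benzyloxy)-3-(methanesulfonyloxy)benzoic acid F2, which half an equivalent of N,N'-dicyclohexylcarbodiimide converts to 4-(benzyloxy)-3-(methanesulfonyloxy)benzoic anhydride F3.
- Heating F1 with F3 and Et3N at about 160 °C (Allan–Robinson condensation) aroylates the methylene carbon, closes the pyranone and leaves the ring A hydroxyls esterified, as the 5,7-di-O-aroyl ester of 10 F4.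
- K2CO3 in aqueous methanol then cleaves the aryl esters, which are far more labile than the mesylate, and gives 10.

Step 7. The chelated 5-OH may sulfate incompletely, leaving partly sulfated salts that are hard to separate. The fallback replaces direct sulfation by a protected sulfate diester, setting out from 12 and returning at 13.
- 12 with 2,2,2-trichloroethyl chlorosulfate, Et3N and 4-(dimethylamino)pyridine in THF should give the neutral tris(2,2,2-trichloroethyl sulfate) of 12 F5, which can be driven to completion and purified on silica.
- Zinc dust and HCO2NH4 in methanol then remove the three trichloroethyl groups and give 13 as its ammonium salt.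

Step 8. Hydroxide may add at C2 and open the pyranone, which carries no ionisable phenol on ring A to deactivate it, in competition with the slow substitution at the sulfonyl sulfur. The fallback exchanges the O3' mask before sulfation for one that fluoride removes, setting out from 11 and returning at 14.
- KOH in MeOH/THF at 50 °C cleaves the mesylate of 11, where the 5-phenoxide protects the pyranone, to give 3-(benzyloxy)-2-[4-(benzyloxy)-3-hydroxyphenyl]-5-hydroxy-7-methoxy-4H-chromen-4-one F6.
- Mitsunobu etherification with 2-(trimethylsilyl)ethanol (PPh3, diisopropyl azodicarboxylate, THF) gives the 3'-O-[2-(trimethylsilyl)ethyl] ether F7, a group that cannot migrate to O4'.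
- Hydrogenolysis (H2, Pd/C) gives 3,5-dihydroxy-2-{4-hydroxy-3-[2-(trimethylsilyl)ethoxy]phenyl}-7-methoxy-4H-chromen-4-one F8.
- Sulfation as in step 7 gives its 3,5,4'-tri-O-sulfate F9.
- Bu4NF in THF/DMF fragments the silylethyl ether under non-hydrolytic conditions and gives 14.

Step 2. Proton transfer from the mesyl methyl group to the enolate, with loss of the sulfonate through sulfene, or retro-aldol on warming, could erode the addition. The fallback removes the basic enolate from the presence of the mesylate, setting out from 3 and returning at 5.
- Enolate 4 is trapped with Me3SiCl at −78 °C to give the ketene silyl acetal [2-(benzyloxy)-1-ethoxyethenyl]oxy(trimethyl)silane F10.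
- F10 is added to 2 with BF3·OEt2 in CH2Cl2 at −78 °C (Mukaiyama aldol), and mild acidic work-up gives 5.

## Further compounds

F1 | step 4 | 2-(benzyloxy)-1-(2,4,6-trihydroxyphenyl)ethan-1-one | O=C(COCc1ccccc1)c1c(O)cc(O)cc1O
F2 | step 4 | 4-(benzyloxy)-3-(methanesulfonyloxy)benzoic acid | O=C(O)c1ccc(OCc2ccccc2)c(OS(C)(=O)=O)c1
F3 | step 4 | 4-(benzyloxy)-3-(methanesulfonyloxy)benzoic anhydride | O=C(OC(=O)c1ccc(OCc2ccccc2)c(OS(C)(=O)=O)c1)c1ccc(OCc2ccccc2)c(OS(C)(=O)=O)c1
F4 | step 4 | 3-(benzyloxy)-2-[4-(benzyloxy)-3-(methanesulfonyloxy)phenyl]-4-oxo-4H-chromene-5,7-diyl bis[4-(benzyloxy)-3-(methanesulfonyloxy)benzoate] | O=c1c(OCc2ccccc2)c(-c2ccc(OCc3ccccc3)c(OS(C)(=O)=O)c2)oc2cc(OC(=O)c3ccc(OCc4ccccc4)c(OS(C)(=O)=O)c3)cc(OC(=O)c3ccc(OCc4ccccc4)c(OS(C)(=O)=O)c3)c12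
F5 | step 7 | 7-methoxy-2-[3-(methanesulfonyloxy)-4-{[(2,2,2-trichloroethoxy)sulfonyl]oxy}phenyl]-4-oxo-4H-chromene-3,5-diyl bis(2,2,2-trichloroethyl) bis(sulfate) | COc1cc(OS(=O)(=O)OCC(Cl)(Cl)Cl)c2c(=O)c(OS(=O)(=O)OCC(Cl)(Cl)Cl)c(-c3ccc(OS(=O)(=O)OCC(Cl)(Cl)Cl)c(OS(C)(=O)=O)c3)oc2c1
F6 | step 8 | 3-(benzyloxy)-2-[4-(benzyloxy)-3-hydroxyphenyl]-5-hydroxy-7-methoxy-4H-chromen-4-one | COc1cc(O)c2c(=O)c(OCc3ccccc3)c(-c3ccc(OCc4ccccc4)c(O)c3)oc2c1
F7 | step 8 | 3-(benzyloxy)-2-{4-(benzyloxy)-3-[2-(trimethylsilyl)ethoxy]phenyl}-5-hydroxy-7-methoxy-4H-chromen-4-one | COc1cc(O)c2c(=O)c(OCc3ccccc3)c(-c3ccc(OCc4ccccc4)c(OCC[Si](C)(C)C)c3)oc2c1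
F8 | step 8 | 3,5-dihydroxy-2-{4-hydroxy-3-[2-(trimethylsilyl)ethoxy]phenyl}-7-methoxy-4H-chromen-4-one | COc1cc(O)c2c(=O)c(O)c(-c3ccc(O)c(OCC[Si](C)(C)C)c3)oc2c1
F9 | step 8 | 7-methoxy-4-oxo-2-{4-(sulfooxy)-3-[2-(trimethylsilyl)ethoxy]phenyl}-4H-chromene-3,5-diyl bis(hydrogen sulfate) | COc1cc(OS(=O)(=O)O)c2c(=O)c(OS(=O)(=O)O)c(-c3ccc(OS(=O)(=O)O)c(OCC[Si](C)(C)C)c3)oc2c1
F10 | step 2 | [2-(benzyloxy)-1-ethoxyethenyl]oxy(trimethyl)silane (silyloxy cis to benzyloxy, as formed from the chelated enolate) | CCO/C(O[Si](C)(C)C)=C/OCc1ccccc1
A1 | alternative 1 | 6-{(3E)-4-[3-(benzyloxy)-4-(methoxymethoxy)phenyl]-2-oxobut-3-en-1-yl}-4-methoxy-2H-pyran-2-one | COc1cc(CC(=O)/C=C/c2ccc(OCOC)c(OCc3ccccc3)c2)oc(=O)c1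
A2 | alternative 1 | (E)-3-[3-(benzyloxy)-4-(methoxymethoxy)phenyl]-1-(2,6-dihydroxy-4-methoxyphenyl)prop-2-en-1-one | COc1cc(O)c(C(=O)/C=C/c2ccc(OCOC)c(OCc3ccccc3)c2)c(O)c1
A3 | alternative 2 | 2-{1-[3-(benzyloxy)-4-(methoxymethoxy)phenyl]-2-oxoethoxy}-4-methoxy-6-(methoxymethoxy)benzaldehyde (racemic) | O=Cc1c(OCOC)cc(OC)cc1OC(C=O)c1ccc(OCOC)c(OCc2ccccc2)c1
A4 | alternative 2 | racemic trans-2-[3-(benzyloxy)-4-(methoxymethoxy)phenyl]-3-hydroxy-7-methoxy-5-(methoxymethoxy)chroman-4-one (2R,3R drawn) | c1cc(OCOC)c(OCc4ccccc4)cc1[C@@H]2[C@H](C(=O)c3c(OCOC)cc(OC)cc3O2)O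
A5 | alternative 3 | 2-ethynyl-7-methoxy-3,5-bis(methoxymethoxy)-4H-chromen-4-one | C#Cc1oc2cc(OC)cc(OCOC)c2c(=O)c1OCOC
A6 | alternative 3 | 3-[(4-methoxybenzyl)oxy]furan | COc1ccc(COc2ccoc2)cc1
A7 | alternative 3 | 2-[3-hydroxy-4-(4-methoxybenzyloxy)phenyl]-7-methoxy-3,5-bis(methoxymethoxy)-4H-chromen-4-one | COCOc1c(-c2ccc(OCc3ccc(OC)cc3)c(O)c2)oc2cc(OC)cc(OCOC)c2c1=O
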